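Retrosynthesis: the C10–C11 bond is cut last, giving the C14 enyne diol 13 and the C26 hexaenyl iodide 26. 26 is cut at C11=C12 (Takai) and C11′=C12′ (Wittig on the C10 dialdehyde 23), and both end groups go back to one epoxy aldehyde 8 (C7=C8 by HWE; C7′–C8′ by Seyferth–Gilbert homologation, C8′–C9′ by Sonogashira coupling).
Enabling feature: the trisubstituted E-alkene C9(CH3)=C10H next to the C10–C11 bond is the retron of a syn-methylmetalation of a terminal alkyne. One flask therefore adds C19 to C9≡C10–H of 13 and joins C10 to the C11 iodide of 26 (two C–C bonds, 9E set, 11E kept).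
Ring A (triol cyclohexane): the vinyl oxirane O–C5–C6–C7=C8 is turned by zerovalent palladium and CO2 into a temporary cis-fused carbonate ring with net retention at C6; methanolysis then frees the 5,6-cis-diol and the alkyne.
Rings B and C (cyclohexane with fused 2,5-dihydrofuran): anti hydride SN2′ opening of the alkynyl oxirane gives the (aS)-allene C6′=C7′=C8′; silver-catalysed 5-endo attack of the C5′ hydroxyl on C8′ closes ring C and converts the axis into C8′(R).
Stereochemistry: C3 and C3′ come from actinol 1; C5, C6 and C5′ from one Katsuki–Sharpless epoxidation; C8′ by centre-to-axis-to-centre transfer; alkene geometries from HWE, stereoretentive couplings, Wittig with thermal equilibration, Takai olefination and syn-carbometalation.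
Forward order: 1 → 8 (steps 1–6); 8 → 13 (steps 7–9); 8 → 26 (steps 10–18); 13 + 26 → 29 (step 19); desilylation → 30 (step 20).

Key step: step 19

Remark: carotenoid locants are used (C1–C20 for the triol half, primed locants for the furanoid half); TBS = tert-butyldimethylsilyl; 1, 9, 15 and 23 are assumed to be purchasable.

Step 1
Reactants: 1 (4R,6R)-4-hydroxy-2,2,6-trimethylcyclohexan-1-one (actinol)
Product: 2 (4R,6R)-4-(TBS-oxy)-2,2,6-trimethylcyclohexan-1-one
Conditions: TBSCl, imidazole, DMF, rt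
Reagents that add atoms: tert-butyldimethylsilyl chloride, CC(C)(C)[Si](C)(C)Cl
Why: Silyl ether formation at the only hydroxyl group; no stereocentre is touched.

Step 2
Reactants: 2 TBS-actinol
Product: 4 (4R)-4-(TBS-oxy)-2,6,6-trimethylcyclohex-1-en-1-yl trifluoromethanesulfonate, via lithium enolate 3 (not isolated)
Conditions: LiN(iPr)2, THF, −78 °C; then PhNTf2, −78 °C → rt
Reagents that add atoms: N-phenylbis(trifluoromethanesulfonimide), O=S(=O)(N(c1ccccc1)S(=O)(=O)C(F)(F)F)C(F)(F)F
Why: Only C5 carries an α-hydrogen, so enolisation is regiospecific and O-triflation should give the tetrasubstituted enol triflate; the C5 centre is removed on purpose.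

Step 3
Reactants: 4 enol triflate
Product: 5 methyl (4R)-4-(TBS-oxy)-2,6,6-trimethylcyclohex-1-ene-1-carboxylate
Conditions: Pd(OAc)2 (5 mol%), PPh3, CO (1 atm), MeOH, Et3N, DMF, 40 °C
Reagents that add atoms: carbon monoxide, [C-]#[O+]; methanol, CO
Why: Palladium-catalysed alkoxycarbonylation of a vinyl triflate installs C7 at the ester oxidation level.

Step 4
Reactants: 5 methyl ester
Product: 6 [(4R)-4-(TBS-oxy)-2,6,6-trimethylcyclohex-1-en-1-yl]methanol
Conditions: i-Bu2AlH (2.5 equiv), CH2Cl2, −78 → 0 °C; aq. potassium sodium tartrate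
Reagents that add atoms: none
Why: 1,2-Reduction of an α,β-unsaturated ester by an aluminium hydride gives the allylic alcohol needed for directed epoxidation.

Step 5
Reactants: 6 allylic alcohol
Product: 7 [(1R,2R,4S)-4-(TBS-oxy)-1,2-epoxy-2,6,6-trimethylcyclohexyl]methanol (oxirane oxygen trans to the silyloxy group)
Conditions: Ti(OiPr)4 (0.3 equiv), D-(−)-diethyl tartrate (0.36 equiv), t-BuOOH, 4 Å molecular sieves, CH2Cl2, −20 °C
Reagents that add atoms: tert-butyl hydroperoxide, CC(C)(C)OO
Why: Katsuki–Sharpless asymmetric epoxidation; the D-(−)-tartrate catalyst should deliver oxygen to the face anti to the C3 silyloxy group, setting C5 and C6 (and the later C5′) by reagent control.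

Step 6
Reactants: 7 epoxy alcohol
Product: 8 (1S,2R,4S)-4-(TBS-oxy)-1,2-epoxy-2,6,6-trimethylcyclohexane-1-carbaldehyde
Conditions: (n-Pr4N)RuO4 (5 mol%), N-methylmorpholine N-oxide, 4 Å molecular sieves, CH2Cl2, rt
Reagents that add atoms: none
Why: Ley–Griffith oxidation of the primary alcohol under neutral conditions; the aldehyde has no α-hydrogen, so C6 cannot epimerise.

Step 7
Reactants: 8 epoxy aldehyde; 9 diethyl [3-(trimethylsilyl)prop-2-yn-1-yl]phosphonate
Product: 11 (E)-enyne epoxide (8 with CHO replaced by (E)-CH=CH–C≡C–SiMe3), via lithiated phosphonate 10 (not isolated)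
Conditions: LiN(SiMe3)2, THF, −78 °C; then 8, −78 → 0 °C
Reagents that add atoms: none
Why: Horner–Wadsworth–Emmons olefination with a propargylic phosphonate should give the 7E enyne, the bulky quaternary C6 reinforcing the usual E preference.

Step 8
Reactants: 11 (E)-enyne epoxide
Product: 12 cis-fused cyclic carbonate of the C5,C6-diol (both C–O bonds on the face of the former oxirane; (E)-CH=CH–C≡C–SiMe3 on C6)
Conditions: Pd2(dba)3·CHCl3 (2.5 mol%), P(OiPr)3 (20 mol%), CO2 (1 atm), THF, 0 °C → rt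
Reagents that add atoms: carbon dioxide, O=C=O
Why: Palladium-catalysed CO2 insertion into a vinyl epoxide (Tsuji–Trost-type ionisation): zerovalent palladium opens C6–O with inversion, the C5 alkoxide is carbonated and recloses on C6 anti to palladium, so two inversions give net retention and the cis-diol carbonate; C1 and C5 carry no hydrogen, so the π-allyl complex cannot escape by β-hydride elimination.

Step 9
Reactants: 12 cyclic carbonate
Product: 13 C14 enyne diol, (3S,5R,6S)-3-(TBS-oxy)-6-[(E)-but-1-en-3-yn-1-yl]-1,1,5-trimethylcyclohexane-5,6-diol (carotenoid locants)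
Conditions: NaOMe (0.3 equiv), MeOH, rt → 40 °C
Reagents that add atoms: none
Why: Methoxide-catalysed methanolysis cleaves both the carbonate ring and the C(sp)–Si bond without touching any stereocentre or the secondary silyl ether.

Step 10
Reactants: 8 epoxy aldehyde
Product: 14 ethynyl epoxide (8 with CHO replaced by C≡CH)
Conditions: dimethyl (1-diazo-2-oxopropyl)phosphonate, K2CO3, MeOH, 0 °C → rt
Reagents that add atoms: dimethyl (1-diazo-2-oxopropyl)phosphonate, CC(=O)C(=[N+]=[N-])P(=O)(OC)OC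
Why: Seyferth–Gilbert homologation in the Ohira–Bestmann variant; the non-enolisable aldehyde and the mild base leave the oxirane and C6′ intact.

Step 11
Reactants: 15 ethyl acetoacetate
Product: 16 ethyl (E)-3-(trifluoromethylsulfonyloxy)but-2-enoate
Conditions: Tf2O, aq. Me4NOH, hexanes, 5 °C
Reagents that add atoms: trifluoromethanesulfonic anhydride, O=S(=O)(OS(=O)(=O)C(F)(F)F)C(F)(F)F
Why: Biphasic O-triflation of the non-chelated ammonium enolate of a β-keto ester should give the enol triflate with triflate trans to the ester (E).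

Step 12
Reactants: 14 ethynyl epoxide; 16 (E)-enol triflate
Product: 17 ethyl (E)-3-methyl-5-[(1,2-epoxy-4-(TBS-oxy)-2,6,6-trimethylcyclohexyl)]pent-2-en-4-ynoate (ring as in 8)
Conditions: Pd(PPh3)4 (5 mol%), CuI (10 mol%), i-Pr2NEt, THF, rt
Reagents that add atoms: none
Why: Sonogashira coupling of a terminal alkyne with an activated vinyl triflate proceeds with retention of alkene geometry, fixing 9′E.

Step 13
Reactants: 17 epoxy enynoate
Product: 18 ethyl (2E)-5-[(2R,4S)-2-hydroxy-4-(TBS-oxy)-2,6,6-trimethylcyclohexylidene]-3-methylpenta-2,4-dienoate with (aS) allene axis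
Conditions: Pd2(dba)3·CHCl3 (2.5 mol%), n-Bu3P (10 mol%), HCO2H/Et3N, THF, rt
Reagents that add atoms: none
Why: Palladium-catalysed formate hydrogenolysis of a propargylic oxirane: anti SN2′ oxidative addition gives an allenyl-palladium alkoxide, formate decarboxylation gives Pd–H, and reductive elimination with retention places H on C8′ anti to the departing C6′–O bond, so the C6′ centre is translated into the (aS) axis and the C5′ hydroxyl is freed.

Step 14
Reactants: 18 (aS)-allenol
Product: 19 ethyl (E)-3-[(2R,6S,7aR)-6-(TBS-oxy)-4,4,7a-trimethyl-2,4,5,6,7,7a-hexahydro-1-benzofuran-2-yl]but-2-enoate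
Conditions: AgNO3 (20 mol%), CaCO3, acetone/H2O, rt, dark
Reagents that add atoms: none
Why: Silver-catalysed 5-endo cycloisomerisation of an α-hydroxyallene: the C5′ oxygen attacks C8′ in the plane of the C6′ substituents, so the (aS) axis is converted stereospecifically into C8′(R) with the side chain trans to the C5′ methyl.

Step 15
Reactants: 19 dihydrofuran enoate
Product: 20 (E)-3-[(2R,6S,7aR)-6-(TBS-oxy)-4,4,7a-trimethyl-2,4,5,6,7,7a-hexahydro-1-benzofuran-2-yl]but-2-en-1-ol
Conditions: i-Bu2AlH (2.5 equiv), CH2Cl2, −78 °C; aq. potassium sodium tartrate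
Reagents that add atoms: none
Why: 1,2-Reduction of the enoate at low temperature under non-basic conditions leaves the base-sensitive C8′–H and the allylic ether untouched.

Step 16
Reactants: 20 allylic alcohol
Product: 22 C15 furanoid triphenylphosphonium bromide (PPh3+ on C11′), via allylic bromide 21 (not isolated)
Conditions: CBr4, PPh3, CH2Cl2, 0 °C; then further PPh3, rt
Reagents that add atoms: tetrabromomethane, BrC(Br)(Br)Br; triphenylphosphine, c1ccc(cc1)P(c1ccccc1)c1ccccc1
Why: Appel bromination followed by SN2 quaternisation of the primary allylic bromide gives the Wittig salt without the acid that a direct hydrobromide route would need.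

Step 17
Reactants: 22 phosphonium bromide; 23 (2E,4E,6E)-2,7-dimethylocta-2,4,6-trienedial
Product: 25 C25 furanoid pentaenal (aldehyde at C12), via phosphorus ylide 24 (not isolated)
Conditions: NaN(SiMe3)2 (1.0 equiv), THF, −78 °C; then 23 (3 equiv), −78 → 0 °C; then heptane, 80 °C, dark (11′Z → 11′E)
Reagents that add atoms: none
Why: Wittig mono-olefination of the symmetrical dialdehyde used in excess; the hindered 11′Z isomer should equilibrate thermally to the all-E aldehyde, as is usual for C11=C12 Wittig products in this series.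

Step 18
Reactants: 25 C25 pentaenal
Product: 26 C26 furanoid (E)-hexaenyl iodide (iodine on C11)
Conditions: CHI3 (3 equiv), CrCl2 (8 equiv), THF/1,4-dioxane, 0 °C → rt, dark
Reagents that add atoms: iodoform, IC(I)I
Why: Takai olefination converts the polyenal into the (E)-vinyl iodide through a gem-dichromium reagent, setting 11E.

Step 19
Reactants: 13 C14 enyne diol; 26 C26 hexaenyl iodide
Product: 29 3,3′-bis-O-TBS ether of 30, via alkenylalane 27 (not isolated), via alkenylzinc chloride 28 (not isolated)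
Conditions: Me3Al (4 equiv), Cp2ZrCl2 (0.25 equiv), CH2Cl2, −20 → 23 °C; volatiles removed; THF, ZnCl2 (1.5 equiv); then 26 (0.7 equiv), Pd2(dba)3 (2.5 mol%), P(2-furyl)3 (10 mol%), THF/DMF, 23 °C, dark; aq. potassium sodium tartrate/NaHCO3
Reagents that add atoms: trimethylaluminium, C[Al](C)C
Why: Cp2ZrCl2-catalysed syn-methylalumination of the terminal alkyne of 13 places CH3 on C9 and aluminium on C10 while the two tertiary hydroxyls are masked in the same flask as a cyclic aluminium diolate; Al→Zn exchange then feeds a zerovalent-palladium cycle (oxidative addition into the C11–I bond of 26 with retention, transmetalation, reductive elimination) that forms the C10–C11 bond. The closest known reaction type is the tandem Negishi carboalumination/Negishi alkenyl–alkenyl coupling, which has been applied to terminal enynes in carotenoid and retinoid assembly with retention of geometry. No ring is closed and no stereocentre is created; the only new stereo-element is the C9=C10 geometry, fixed as E by the syn addition, while the 11E geometry of 26 is carried through. The step needs chemoselectivity for the alkyne over the C7=C8 alkene and the polyene (terminal alkynes react far faster), tolerance of the silyl ethers, and survival of the acid-sensitive C8′–O allylic ether, which is why excess Me3Al is stripped off and the coupling is run through the less Lewis-acidic alkenylzinc in THF/DMF with the iodide as the limiting partner.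

Step 20
Reactants: 29 bis-silyl ether
Product: 30 (3S,5R,6S,3′S,5′R,8′R)-5′,8′-epoxy-5,6,5′,8′-tetrahydro-β,β-carotene-3,5,6,3′-tetrol (target)
Conditions: Bu4NF (6 equiv), THF, 0 °C → rt, dark, argon
Reagents that add atoms: none
Why: Fluoride cleavage of the two secondary silyl ethers under basic, non-acidic conditions should leave the furanoid C8′ centre, the tertiary allylic diol and the all-E nonaene unchanged.

Compound list
1 | (4R,6R)-4-hydroxy-2,2,6-trimethylcyclohexan-1-one (actinol) | O=C1C(C)(C)C[C@H](O)C[C@H]1C | starting material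
2 | (4R,6R)-4-(TBS-oxy)-2,2,6-trimethylcyclohexan-1-one | O=C1C(C)(C)C[C@H](O[Si](C)(C)C(C)(C)C)C[C@H]1C | intermediate
3 | lithium enolate of 2 | CC1=C([O-])C(C)(C)C[C@H](O[Si](C)(C)C(C)(C)C)C1.[Li+] | intermediate
4 | (4R)-4-(TBS-oxy)-2,6,6-trimethylcyclohex-1-en-1-yl trifluoromethanesulfonate | CC1=C(OS(=O)(=O)C(F)(F)F)C(C)(C)C[C@H](O[Si](C)(C)C(C)(C)C)C1 | intermediate
5 | methyl (4R)-4-(TBS-oxy)-2,6,6-trimethylcyclohex-1-ene-1-carboxylate | CC1=C(C(=O)OC)C(C)(C)C[C@H](O[Si](C)(C)C(C)(C)C)C1 | intermediate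
6 | [(4R)-4-(TBS-oxy)-2,6,6-trimethylcyclohex-1-en-1-yl]methanol | CC1=C(CO)C(C)(C)C[C@H](O[Si](C)(C)C(C)(C)C)C1 | intermediate
7 | [(1R,2R,4S)-4-(TBS-oxy)-1,2-epoxy-2,6,6-trimethylcyclohexyl]methanol | OC[C@@]12O[C@]1(C)C[C@@H](O[Si](C)(C)C(C)(C)C)CC2(C)C | intermediate
8 | (1S,2R,4S)-4-(TBS-oxy)-1,2-epoxy-2,6,6-trimethylcyclohexane-1-carbaldehyde | O=C[C@@]12O[C@]1(C)C[C@@H](O[Si](C)(C)C(C)(C)C)CC2(C)C | intermediate
9 | diethyl [3-(trimethylsilyl)prop-2-yn-1-yl]phosphonate | CCOP(=O)(CC#C[Si](C)(C)C)OCC | starting material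
10 | lithiated phosphonate from 9 | [Li+].CCOP(=O)([CH-]C#C[Si](C)(C)C)OCC | intermediate
11 | (E)-enyne epoxide (8 with (E)-CH=CH–C≡C–SiMe3 in place of CHO) | C[Si](C)(C)C#C/C=C/[C@@]12O[C@]1(C)C[C@@H](O[Si](C)(C)C(C)(C)C)CC2(C)C | intermediate
12 | cis-fused C5,C6 cyclic carbonate bearing (E)-CH=CH–C≡C–SiMe3 on C6 | C[Si](C)(C)C#C/C=C/[C@@]12OC(=O)O[C@]1(C)C[C@@H](O[Si](C)(C)C(C)(C)C)CC2(C)C | intermediate
13 | C14 enyne diol, (3S,5R,6S)-3-(TBS-oxy)-6-[(E)-but-1-en-3-yn-1-yl]-1,1,5-trimethylcyclohexane-5,6-diol | C#C/C=C/[C@]1(O)C(C)(C)C[C@H](O[Si](C)(C)C(C)(C)C)C[C@@]1(C)O | intermediate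
14 | ethynyl epoxide (8 with C≡CH in place of CHO) | C#C[C@@]12O[C@]1(C)C[C@@H](O[Si](C)(C)C(C)(C)C)CC2(C)C | intermediate
15 | ethyl acetoacetate | CCOC(=O)CC(C)=O | starting material
16 | ethyl (E)-3-(trifluoromethylsulfonyloxy)but-2-enoate | CCOC(=O)/C=C(\C)OS(=O)(=O)C(F)(F)F | intermediate
17 | epoxy enynoate, ethyl (E)-3-methyl-5-(epoxycyclohexyl)pent-2-en-4-ynoate (ring as in 8) | CCOC(=O)/C=C(\C)C#C[C@@]12O[C@]1(C)C[C@@H](O[Si](C)(C)C(C)(C)C)CC2(C)C | intermediate
18 | (aS)-allenol, ethyl (2E)-5-[(2R,4S)-2-hydroxy-4-(TBS-oxy)-2,6,6-trimethylcyclohexylidene]-3-methylpenta-2,4-dienoate | CCOC(=O)/C=C(\C)C([H])=[C@]=C1C(C)(C)C[C@H](O[Si](C)(C)C(C)(C)C)C[C@@]1(C)O | intermediate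
19 | ethyl (E)-3-[(2R,6S,7aR)-6-(TBS-oxy)-4,4,7a-trimethyl-2,4,5,6,7,7a-hexahydro-1-benzofuran-2-yl]but-2-enoate | CCOC(=O)/C=C(\C)[C@H]1C=C2C(C)(C)C[C@H](O[Si](C)(C)C(C)(C)C)C[C@@]2(C)O1 | intermediate
20 | (E)-3-[(2R,6S,7aR)-6-(TBS-oxy)-4,4,7a-trimethyl-2,4,5,6,7,7a-hexahydro-1-benzofuran-2-yl]but-2-en-1-ol | OC/C=C(\C)[C@H]1C=C2C(C)(C)C[C@H](O[Si](C)(C)C(C)(C)C)C[C@@]2(C)O1 | intermediate
21 | allylic bromide from 20 (Br on C11′) | BrC/C=C(\C)[C@H]1C=C2C(C)(C)C[C@H](O[Si](C)(C)C(C)(C)C)C[C@@]2(C)O1 | intermediate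
22 | C15 furanoid triphenylphosphonium bromide | [Br-].C(/C=C(\C)[C@H]1C=C2C(C)(C)C[C@H](O[Si](C)(C)C(C)(C)C)C[C@@]2(C)O1)[P+](c1ccccc1)(c1ccccc1)c1ccccc1 | intermediate
23 | (2E,4E,6E)-2,7-dimethylocta-2,4,6-trienedial | O=C/C(C)=C/C=C/C=C(\C)C=O | starting material
24 | phosphorus ylide from 22 | C(=P(c1ccccc1)(c1ccccc1)c1ccccc1)/C=C(\C)[C@H]1C=C2C(C)(C)C[C@H](O[Si](C)(C)C(C)(C)C)C[C@@]2(C)O1 | intermediate
25 | C25 pentaenal, (2E,4E,6E,8E,10E)-2,7-dimethyl-11-[(2R,6S,7aR)-6-(TBS-oxy)-4,4,7a-trimethyl-2,4,5,6,7,7a-hexahydro-1-benzofuran-2-yl]dodeca-2,4,6,8,10-pentaenal | O=C/C(C)=C/C=C/C=C(C)/C=C/C=C(\C)[C@H]1C=C2C(C)(C)C[C@H](O[Si](C)(C)C(C)(C)C)C[C@@]2(C)O1 | intermediate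
26 | C26 hexaenyl iodide, (1E,3E,5E,7E,9E,11E)-1-iodo-3,8-dimethyl-12-[(2R,6S,7aR)-6-(TBS-oxy)-4,4,7a-trimethyl-2,4,5,6,7,7a-hexahydro-1-benzofuran-2-yl]trideca-1,3,5,7,9,11-hexaene | I/C=C/C(C)=C/C=C/C=C(C)/C=C/C=C(\C)[C@H]1C=C2C(C)(C)C[C@H](O[Si](C)(C)C(C)(C)C)C[C@@]2(C)O1 | intermediate
27 | (E)-alkenyl(dimethyl)alane from 13 with the diol bound as a methylaluminium diolate | C[Al](C)/C=C(\C)/C=C/[C@@]12O[Al](C)O[C@]1(C)C[C@@H](O[Si](C)(C)C(C)(C)C)CC2(C)C | intermediate
28 | (E)-alkenylzinc chloride from 27 | Cl[Zn]/C=C(\C)/C=C/[C@@]12O[Al](C)O[C@]1(C)C[C@@H](O[Si](C)(C)C(C)(C)C)CC2(C)C | intermediate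
29 | 3,3′-bis-O-TBS ether of 30 | CC(/C=C/C=C(C)/C=C/[C@]1(O)C(C)(C)C[C@H](O[Si](C)(C)C(C)(C)C)C[C@@]1(C)O)=C\C=C\C=C(C)\C=C\C=C(/C)[C@H]1C=C2C(C)(C)C[C@H](O[Si](C)(C)C(C)(C)C)C[C@@]2(C)O1 | intermediate
30 | (3S,5R,6S,3′S,5′R,8′R)-5′,8′-epoxy-5,6,5′,8′-tetrahydro-β,β-carotene-3,5,6,3′-tetrol | CC(/C=C/C=C(C)/C=C/[C@]1(O)C(C)(C)C[C@H](O)C[C@@]1(C)O)=C\C=C\C=C(C)\C=C\C=C(/C)[C@H]1C=C2C(C)(C)C[C@H](O)C[C@@]2(C)O1 | target

Total step count: 20. Longest linear sequence: 16 steps (steps 1–6, 10, 12–20).

Steps most likely to fail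

Step 19. The Lewis-acidic aluminium and zinc species may ionise the C8′–O bond of 26 (epimerisation or opening of ring C), and the alkenyl metal may be protonated or homocoupled before it meets the iodide. Fallback: setting out from 13, the same Zr-catalysed methylalumination is quenched with I2 to give the (E)-dienyl iodide F1. Palladium-catalysed stannylation with (Bu3Sn)2 and Pd(PPh3)4 converts it into the (E)-dienylstannane F2. A neutral Stille coupling of F2 with 26 (Pd2(dba)3, AsPh3, DMF, rt) returns to the route at 29, so the furanoid partner never meets an aluminium or zinc reagent.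

Step 13. Anti selectivity may leak through palladium exchange on the allenyl-palladium intermediate, hydride may be delivered at C6′ to give the alkyne, or the vinylallene may be reduced further. Fallback: setting out from 8, HWE olefination with triethyl 3-methyl-4-phosphonocrotonate gives the epoxy dienoate F3, and i-Bu2AlH reduction gives the epoxy dienol F4. A trace of pyridinium p-toluenesulfonate in CH2Cl2 then triggers the classical 5,6-epoxide → 5,8-furanoid rearrangement. This gives 20 together with its C8′ epimer F5, which is removed by chromatography; the route is rejoined at 20. The fallback is shorter, but C8′ is not controlled and about half of the material is lost.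

Step 8. Zerovalent palladium may fail to ionise the tetrasubstituted oxirane, or the π-allyl complex may be captured at C8 by the alkoxide to give a dihydrofuran before CO2 is taken up. Fallback: setting out from 2, the potassium enolate (KN(SiMe3)2) is hydroxylated with the enantiomer of (camphorsulfonyl)oxaziridine that delivers oxygen anti to the C3 silyloxy group, giving the α-hydroxy ketone F6. LiC≡C–C≡C–SiMe3 then adds axially, anti to the C5 oxygen, to give the cis-diol diyne F7. LiAlH4 in THF reduces the triple bond next to the carbinol by hydroxyl-directed trans-hydroalumination to the (E)-enyne F8. NaOMe in MeOH removes the silyl cap and rejoins the route at 13.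

Further compounds
F1 | step 19 | (E)-dienyl iodide, 13 with C≡CH replaced by (E)-C(CH3)=CH–I | I/C=C(\C)/C=C/[C@]1(O)C(C)(C)C[C@H](O[Si](C)(C)C(C)(C)C)C[C@@]1(C)O
F2 | step 19 | (E)-dienyl(tributyl)stannane corresponding to F1 | CCCC[Sn](CCCC)(CCCC)/C=C(\C)/C=C/[C@]1(O)C(C)(C)C[C@H](O[Si](C)(C)C(C)(C)C)C[C@@]1(C)O
F3 | step 13 | epoxy dienoate, ethyl (2E,4E)-3-methyl-5-(epoxycyclohexyl)penta-2,4-dienoate (ring as in 8) | CCOC(=O)/C=C(C)/C=C/[C@@]12O[C@]1(C)C[C@@H](O[Si](C)(C)C(C)(C)C)CC2(C)C
F4 | step 13 | epoxy dienol from F3 | OC/C=C(C)/C=C/[C@@]12O[C@]1(C)C[C@@H](O[Si](C)(C)C(C)(C)C)CC2(C)C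
F5 | step 13 | C8′ epimer of 20, (2S,6S,7aR)-configured | OC/C=C(\C)[C@@H]1C=C2C(C)(C)C[C@H](O[Si](C)(C)C(C)(C)C)C[C@@]2(C)O1
F6 | step 8 | α-hydroxy ketone, 2 with OH on C5 trans to the silyloxy group | O=C1C(C)(C)C[C@H](O[Si](C)(C)C(C)(C)C)C[C@@]1(C)O
F7 | step 8 | cis-diol diyne, C6 adduct of F6 with C≡C–C≡C–SiMe3 | C[Si](C)(C)C#CC#C[C@]1(O)C(C)(C)C[C@H](O[Si](C)(C)C(C)(C)C)C[C@@]1(C)O
F8 | step 8 | C-silylated 13 ((E)-CH=CH–C≡C–SiMe3 on C6) | C[Si](C)(C)C#C/C=C/[C@]1(O)C(C)(C)C[C@H](O[Si](C)(C)C(C)(C)C)C[C@@]1(C)O
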